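**Retrosynthetic overview**

- The strategy rests on ring B: the C6(axial β-O-isovaleryl)–C7(α-OH)–C8(CH3)=C9 array is read as the ene retron of a C7=C8 alkene with an axial H9α, so the C7–O bond is disconnected to that alkene plus singlet oxygen.
- The (13E)-C13=C14–C15–OH terminus is disconnected to a tertiary C13 vinyl carbinyl isovalerate ([3,3] ester shift, then selective deacylation); both isovalerates come from one double acylation of a 6β,13-diol.
- The 6β-alcohol with the C7=C8 alkene is traced to (+)-larixol by oxidation at C6, conjugation of the 8(17) alkene and α-face hydride delivery.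
- No ring is formed: rings A and B and all twenty skeletal carbons come intact from larixol. The order of events is C6 inversion, acylation, C7 oxygenation with alkene shift to C8=C9, ester shift 13→15, deacylation.

Key step: step 5

Assumption: (+)-larixol is taken as a commercial chiral-pool diterpene. Labdane numbering is used (C17 is the methyl on C8, C20 the methyl on C10, and α is the face opposite the C10 methyl).

**Route**

Step 1
Reactants: 1 (+)-larixol, (13S)-labda-8(17),14-diene-6α,13-diol
Product: 2 (13S)-13-hydroxylabda-8(17),14-dien-6-one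
Conditions: Dess–Martin periodinane (1.3 equiv), pyridine, CH2Cl2, 0 °C to rt
Reagents that add atoms: none
Why: Dess–Martin oxidation should convert only the secondary 6α-carbinol into the ketone, because the tertiary vinyl carbinol at C13 has no carbinol hydrogen and this chromium-free oxidant does not trigger its oxidative allylic transposition, and no stereocentre is created.

Step 2
Reactants: 2 (13S)-13-hydroxylabda-8(17),14-dien-6-one
Product: 3 (13S)-13-hydroxylabda-7,14-dien-6-one
Conditions: NaOMe (0.2 equiv), MeOH, rt
Reagents that add atoms: none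
Why: Methoxide-mediated prototropic isomerisation through the extended dienolate should move the exocyclic 8(17) alkene into conjugation as the C7=C8 enone, and reprotonation under equilibrating conditions should keep the trans ring fusion at C5 and the equatorial C9 side chain as the preferred arrangement.

Step 3
Reactants: 3 (13S)-13-hydroxylabda-7,14-dien-6-one
Product: 4 (13S)-labda-7,14-diene-6β,13-diol
Conditions: LiAlH4, Et2O, −20 to 0 °C; then H2O, aq. NaOH
Reagents that add atoms: none
Why: 1,2-Hydride reduction of the β,β-disubstituted enone should deliver hydride to C6 from the open α face, the β face being blocked by the syn-axial C4β and C10 methyl groups, which sets C6 as the axial 6β-alcohol and leaves the tertiary carbinol untouched.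

Step 4
Reactants: 4 (13S)-labda-7,14-diene-6β,13-diol; 5 isovaleric anhydride
Product: 6 (13S)-labda-7,14-diene-6β,13-diyl bis(isovalerate)
Conditions: 5 (6 equiv), DMAP (2 equiv), Et3N, toluene, 70 °C
Reagents that add atoms: isovaleric anhydride, CC(C)CC(=O)OC(=O)CC(C)C
Why: DMAP-catalysed acyl transfer (Steglich–Höfle acylation) with excess anhydride and warming should esterify both the hindered axial allylic 6β-hydroxyl and the tertiary 13-hydroxyl under basic conditions that cannot ionise either allylic C–O bond, with retention at C6 and C13 because only O–H bonds are broken.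

Step 5
Reactants: 6 (13S)-labda-7,14-diene-6β,13-diyl bis(isovalerate)
Product: 8 (13S)-7α-hydroxylabda-8,14-diene-6β,13-diyl bis(isovalerate), via 7α-hydroperoxide 7 (not isolated)
Conditions: O2, tetraphenylporphyrin (1 mol%), white LED light, CH2Cl2, −20 °C; then PPh3 (1.2 equiv), −20 °C to rt
Reagents that add atoms: dioxygen, O=O
Why: Sensitised singlet oxygen should approach the C7=C8 alkene of 6 from the α face as a perepoxide-like complex, bond to C7 and take the axial H9α onto its terminal oxygen in one suprafacial event (Schenck ene reaction), so that the alkene moves to the tetrasubstituted C8=C9 position and hydroperoxide 7 forms, whose O–O bond PPh3 then cleaves at once without touching C7. The closest known reaction type is the photooxygenation of trisubstituted ring alkenes in steroids and terpenoids, in which oxygen enters cis to an axial allylic hydrogen. No ring is closed, so no closure mode applies. The one new stereocentre, C7, should be 7α because the β face is screened by the axial C10 methyl and the axial 6β-isovalerate and because the hydrogen donor H9α lies on the α face, and the C9 stereocentre is consumed in the transfer. The step needs α-face attack, C–O bonding at C7, hydrogen transfer from C9 and not from the C17 methyl or C6, and an untouched chain alkene: these are secured in turn by the facial screening, by the perpendicular alignment of H9α on the more substituted C6/C9 side of the alkene (cis effect), by the in-plane pseudoequatorial H6α geminal to the ester, and by the poorly nucleophilic monosubstituted vinyl group. Abstraction from C17 remains the main competitor, and its 8(17)-ene isomer is to be removed by chromatography at the stage of 8.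

Step 6
Reactants: 8 (13S)-7α-hydroxylabda-8,14-diene-6β,13-diyl bis(isovalerate)
Product: 9 (13E)-7α-hydroxylabda-8,13-diene-6β,15-diyl bis(isovalerate)
Conditions: PdCl2(MeCN)2 (5 mol%), THF, rt
Reagents that add atoms: none
Why: Divalent palladium should bind the unhindered terminal vinyl group and trigger the cyclisation-induced [3,3] allylic ester shift (Overman-type rearrangement) from tertiary C13 to primary C15 through a chair 1,3-dioxan-2-ylium intermediate with the C12 chain equatorial, which should favour the 13E alkene (any Z isomer to be removed on AgNO3-impregnated silica), while the tetrasubstituted ring alkene, the free 7-hydroxyl and the non-allylic 6β-ester should not engage the catalyst.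

Step 7
Reactants: 9 (13E)-7α-hydroxylabda-8,13-diene-6β,15-diyl bis(isovalerate)
Product: 10 (13E)-6β-isovaleroyloxylabda-8,13-diene-7α,15-diol (target)
Conditions: K2CO3 (0.2 equiv), MeOH, 0 °C
Reagents that add atoms: none
Why: Carbonate-catalysed methanolysis (transesterification) should remove only the exposed primary allylic isovalerate, because the axial 6β-ester is screened by the syn-axial C4β and C10 methyl groups and its trans-diaxial relation to the 7α-hydroxyl rules out acyl migration.

**Compound list**

1 | (+)-larixol, (13S)-labda-8(17),14-diene-6α,13-diol | C=C1[C@H](CC[C@](C)(O)C=C)[C@@]2(C)CCCC(C)(C)[C@@H]2[C@@H](O)C1 | starting material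
2 | (13S)-13-hydroxylabda-8(17),14-dien-6-one | C=C1[C@H](CC[C@](C)(O)C=C)[C@@]2(C)CCCC(C)(C)[C@@H]2C(=O)C1 | intermediate
3 | (13S)-13-hydroxylabda-7,14-dien-6-one | O=C1C=C(C)[C@H](CC[C@](C)(O)C=C)[C@@]2(C)CCCC(C)(C)[C@H]12 | intermediate
4 | (13S)-labda-7,14-diene-6β,13-diol | O[C@@H]1C=C(C)[C@H](CC[C@](C)(O)C=C)[C@@]2(C)CCCC(C)(C)[C@H]12 | intermediate
5 | isovaleric anhydride | CC(C)CC(=O)OC(=O)CC(C)C | starting material
6 | (13S)-labda-7,14-diene-6β,13-diyl bis(isovalerate) | CC(C)CC(=O)O[C@@H]1C=C(C)[C@H](CC[C@](C)(OC(=O)CC(C)C)C=C)[C@@]2(C)CCCC(C)(C)[C@H]12 | intermediate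
7 | (13S)-7α-hydroperoxylabda-8,14-diene-6β,13-diyl bis(isovalerate) | CC1=C(CC[C@](C)(OC(=O)CC(C)C)C=C)[C@@]2(C)CCCC(C)(C)[C@@H]2[C@H](OC(=O)CC(C)C)[C@H]1OO | intermediate (not isolated)
8 | (13S)-7α-hydroxylabda-8,14-diene-6β,13-diyl bis(isovalerate) | CC1=C(CC[C@](C)(OC(=O)CC(C)C)C=C)[C@@]2(C)CCCC(C)(C)[C@@H]2[C@H](OC(=O)CC(C)C)[C@H]1O | intermediate
9 | (13E)-7α-hydroxylabda-8,13-diene-6β,15-diyl bis(isovalerate) | CC1=C(CC/C(C)=C/COC(=O)CC(C)C)[C@@]2(C)CCCC(C)(C)[C@@H]2[C@H](OC(=O)CC(C)C)[C@H]1O | intermediate
10 | (13E)-6β-isovaleroyloxylabda-8,13-diene-7α,15-diol | CC1=C(CC/C(C)=C/CO)[C@@]2(C)CCCC(C)(C)[C@@H]2[C@H](OC(=O)CC(C)C)[C@H]1O | target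

**Step count and risks**

Total step count: 7. Longest linear sequence: 7 steps, from 1.

Steps most likely to fail:

1. Step 5. The perepoxide may take a hydrogen from the freely rotating C17 methyl instead of the axial H9α, which would divert material to the exocyclic 8(17)-ene hydroperoxide; slow oxygenation of the ester-deactivated alkene may also allow allylic hydroperoxide rearrangement. The fallback makes the C7–O bond by epoxidation and the C8=C9 alkene by anti elimination; it sets out from 6 and comes back at 8. mCPBA (NaHCO3, CH2Cl2, 0 °C) should epoxidise only the trisubstituted ring alkene, from the open α face, to give (13S)-7α,8α-epoxylabd-14-ene-6β,13-diyl bis(isovalerate) F1. Silyl triflate-mediated epoxide-to-allylic-ether isomerisation (TMSOTf, 2,6-lutidine, toluene, −78 °C, then DBU) should open the tertiary C8–O bond and remove the anti-periplanar axial H9α from the axial 8β leaving group (Zaitsev-type elimination). This would give (13S)-7α-trimethylsilyloxylabda-8,14-diene-6β,13-diyl bis(isovalerate) F2, in which the C7–O bond from the epoxidation is never broken. Brief K2CO3/MeOH at 0 °C should remove the silyl group and return 8.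

2. Step 6. The Lewis-acidic divalent palladium salt may ionise the allylic 7α-hydroxyl or the tertiary ester (elimination to dienes) instead of templating the shift, and geometric control at the new C13=C14 alkene may be incomplete, with isomers that are hard to separate at this polar stage. The fallback moves the ester shift ahead of the oxygenation and masks the chain alkene as an enal; it sets out from 6 and comes back at 10. PdCl2(MeCN)2 in THF should convert 6 into (13E)-labda-7,13-diene-6β,15-diyl bis(isovalerate) F3; the ring allylic ester cannot shift because its alkene terminus C8 is fully substituted. K2CO3/MeOH at 0 °C should free the primary alcohol, (13E)-15-hydroxylabda-7,13-dien-6β-yl isovalerate F4, and MnO2 in CH2Cl2 should oxidise it to (13E)-6β-isovaleroyloxylabda-7,13-dien-15-al F5, at which stage geometric isomers are to be separated. The conjugated, electron-poor chain alkene of F5 should be inert to singlet oxygen, so photooxygenation (O2, tetraphenylporphyrin, light, CH2Cl2, −20 °C) should give (13E)-7α-hydroperoxy-6β-isovaleroyloxylabda-8,13-dien-15-al F6. PPh3 in the same flask should reduce it to (13E)-7α-hydroxy-6β-isovaleroyloxylabda-8,13-dien-15-al F7, and Luche reduction (NaBH4, CeCl3·7H2O, MeOH, −40 °C) should then give 10.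

3. Step 4. Exhaustive acylation may stall at the tertiary 13-hydroxyl, or the forcing conditions may dehydrate the axial allylic 6β-alcohol. The fallback separates the two acylations around the reduction so that each faces a single hydroxyl; it sets out from 3 and comes back at 6. Isovaleric anhydride 5 with DMAP and Et3N at 80 °C, applied to enone 3 (which has no ionisable secondary allylic alcohol yet), should give (13S)-6-oxolabda-7,14-dien-13-yl isovalerate F8. Luche reduction (NaBH4, CeCl3·7H2O, MeOH, −20 °C), again from the α face and sparing the tertiary ester, should give (13S)-6β-hydroxylabda-7,14-dien-13-yl isovalerate F9. Acylation of the one remaining hydroxyl (5, DMAP, CH2Cl2, 40 °C) should return 6.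

**Further compounds**

F1 | step 5 | (13S)-7α,8α-epoxylabd-14-ene-6β,13-diyl bis(isovalerate) | CC(C)CC(=O)O[C@@H]1[C@H]2O[C@@]2(C)[C@H](CC[C@](C)(OC(=O)CC(C)C)C=C)[C@@]3(C)CCCC(C)(C)[C@H]13
F2 | step 5 | (13S)-7α-trimethylsilyloxylabda-8,14-diene-6β,13-diyl bis(isovalerate) | CC1=C(CC[C@](C)(OC(=O)CC(C)C)C=C)[C@@]2(C)CCCC(C)(C)[C@@H]2[C@H](OC(=O)CC(C)C)[C@H]1O[Si](C)(C)C
F3 | step 6 | (13E)-labda-7,13-diene-6β,15-diyl bis(isovalerate) | CC(C)CC(=O)O[C@@H]1C=C(C)[C@H](CC/C(C)=C/COC(=O)CC(C)C)[C@@]2(C)CCCC(C)(C)[C@H]12
F4 | step 6 | (13E)-15-hydroxylabda-7,13-dien-6β-yl isovalerate | CC(C)CC(=O)O[C@@H]1C=C(C)[C@H](CC/C(C)=C/CO)[C@@]2(C)CCCC(C)(C)[C@H]12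
F5 | step 6 | (13E)-6β-isovaleroyloxylabda-7,13-dien-15-al | CC(C)CC(=O)O[C@@H]1C=C(C)[C@H](CC/C(C)=C/C=O)[C@@]2(C)CCCC(C)(C)[C@H]12
F6 | step 6 | (13E)-7α-hydroperoxy-6β-isovaleroyloxylabda-8,13-dien-15-al | CC1=C(CC/C(C)=C/C=O)[C@@]2(C)CCCC(C)(C)[C@@H]2[C@H](OC(=O)CC(C)C)[C@H]1OO
F7 | step 6 | (13E)-7α-hydroxy-6β-isovaleroyloxylabda-8,13-dien-15-al | CC1=C(CC/C(C)=C/C=O)[C@@]2(C)CCCC(C)(C)[C@@H]2[C@H](OC(=O)CC(C)C)[C@H]1O
F8 | step 4 | (13S)-6-oxolabda-7,14-dien-13-yl isovalerate | O=C1C=C(C)[C@H](CC[C@](C)(OC(=O)CC(C)C)C=C)[C@@]2(C)CCCC(C)(C)[C@H]12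
F9 | step 4 | (13S)-6β-hydroxylabda-7,14-dien-13-yl isovalerate | O[C@@H]1C=C(C)[C@H](CC[C@](C)(OC(=O)CC(C)C)C=C)[C@@]2(C)CCCC(C)(C)[C@H]12
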